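# Proposed synthesis of CNP0250921.1 by para-quinone methide cycloetherification onto a pre-set C3 centre

## The problem

The target is a linear trimer of phenylpropanoid units in which two trans-2-aryl-3-(hydroxymethyl)-7-methoxy-2,3-dihydrobenzofurans are joined head to tail: guaiacyl ring A sits on C2 of unit 1 (benzo ring B, furan ring C), C5 of ring B carries C2′ of unit 2 (furan ring D, benzo ring E), and ring E ends in an (E)-3-hydroxyprop-1-enyl chain. The four stereocentres, (2R,3S,2′R,3′S), form two trans pairs. Within a pair C3 can dictate C2, because the benzylic C2–O bond is made, and can be re-made, through a planar cation or quinone methide. The two pairs are insulated from each other by ring B, so absolute configuration has to be brought in twice by a reagent. The fragile features are the free guaiacol (easily oxidised), the benzylic aryl ether bonds O1–C2 and O1′–C2′ (open to acid ionisation, hydrogenolysis and dehydrogenation to benzofurans), the cinnamyl alcohol, and the 3-hydroxymethyl groups, which can be lost as formaldehyde from a C2 cation. The feature that enables the key step is that C2 is bonded to ring A para to its free hydroxyl. Two-electron oxidation of ring A therefore gives a para-quinone methide whose exocyclic carbon is C2, and the phenolic oxygen of ring B then lies five atoms away (O1, C7a, C3a, C3, C2). Unit 2 has no such handle, since the oxygen para to C2′ is O1, already an ether.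

## Retrosynthesis

**End game.** Target 28 is traced to its bis-silyl ether 27, then to cinnamate 26 and to aldehyde 25 by cutting the side-chain C=C bond. The cinnamyl alcohol is the most acid- and hydrogenation-sensitive group, so it is made last. Aldehyde 25 carries all four stereocentres and both furan rings. The forward steps need only an (E)-selective Wittig olefination, a 1,2-reduction and a fluoride desilylation.

**Ring D.** Aldehyde 25 is cut at O1′–C2′ and at C2′–C3′, leading through phenol 24, diol 23 and aldol adduct 22 to aldehyde 18 and imide 20 (as its boron enolate 21). A quinone methide cannot be used here because O1 is etherified. Hydride abstraction from a C2′ methylene would have to be carried out beside ring C, which is itself prone to dehydrogenation. The oxidation level at C2′ is therefore supplied by the formyl group that 18 already carries. The auxiliary aldol sets C3′, and the carbinol is later ionised and closed trans. The forward reaction must give α-facial control in the aldol and ionise only the benzylic C–OH.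

**Ring C (key cut).** Aldehyde 18 is the bis-silyl ether of 17, and 17 is cut at O1–C2 to diphenol 15 through quinone methide 16. Against an aldol/dehydration construction, this cut lets C2 enter as a plain methylene, adds no throw-away stereocentre and uses the free phenol of ring A that the target itself has. The para-formyl group on ring B does double duty: it shields the ring-B phenol from the oxidant, and it becomes C2′ in the next disconnection. Precursor 15 has one stereocentre and no ring other than the arenes. The forward step must oxidise ring A only, close the five-membered ring and place the aryl group trans to the C3 substituent.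

**C2–C3 bond.** Diphenol 15 is traced through acetal 14 and alcohol 13 to alkylated imide 12. This is cut at C2–C3 into the sodium enolate 11 of imide 8 and benzylic bromide 10 (from alcohol 9). An auxiliary alkylation is preferred to catalytic alternatives because the arylacetyl enolate is easily formed and the facial outcome is predictable. The forward step must avoid proton exchange at the acidic α-aryl centre.

**Common arylacetic acid.** Rings B and E have the same substitution pattern (oxygen, methoxy, formyl, acetic acid arm). Imides 8 and 20 are therefore both made from one batch of mixed pivalic anhydride 6, prepared from acid 5 and divided between auxiliaries 7 and 19. The alkylation and the boron aldol use opposite enolate faces, hence the two antipodes. Acid 5 is cut at the aryl–CH2 bond to ester 4, bromide 3, aldehyde 2 and 5-bromovanillin 1. The forward reaction is a palladium-catalysed coupling with a zinc ester enolate that tolerates the acetal.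

## Roads not taken

**Alternative 1:** Both C2–C3 bonds are cut at once.

- Forward key step: bis(aryldiazoacetate) A2 would be treated with Rh2(S-PTTL)4 so that each carbenoid inserts into the neighbouring benzylic ether C–H bond. Sodium methoxide would then epimerise both C3 esters to give triester A1.
- Merits: two rings, two C–C bonds and four stereocentres in one flask, under catalyst rather than auxiliary control. The precursor is assembled by simple etherifications, and one hydride reduction would later deliver all three primary alcohols. In step count this road is probably shorter than the chosen one.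
- Weak points: insertions of this type give the 2,3-cis relationship first, so A1 depends on base epimerisation at two centres that each sit β to an aryloxy leaving group (risk of ring-opening by elimination) and in the presence of a Michael-accepting acrylate. The catalyst must override any bias of the first-formed unit in the second insertion. A compound with two diazo groups also invites carbene dimerisation and attack on the electron-rich arenes.
- Comparison: the chosen plan cannot match the brevity. It sets against it that each stereocentre pair comes from a separately checkable auxiliary reaction, and that the trans relationship arises directly in the ring closure (17 and 25) rather than by later epimerisation.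

**Alternative 2:** The C3–H bond and a temporary C–Si bond are cut.

- Forward key step: hydrodimethylsilyl ether A4 would undergo intramolecular hydrosilylation with the zerovalent platinum complex Pt2(dvtms)3 to give oxasilacyclopentane A3. Oxidation of the C–Si bond and closure of ring C would follow.
- Merits: C3 is set catalytically by the neighbouring carbinol, and the hydroxymethyl group arrives at the right oxidation level. In atom economy of the stereo-setting step this road is better than a stoichiometric auxiliary.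
- Weak points: the carbinol centre of A4 must first be made enantioselectively, and it is then ionised when ring C closes, so one asymmetric operation is spent on a centre that is re-formed. The 1,1-diaryl-type alkene is a sluggish hydrosilylation substrate. The aryl bromide of A3 still has to be converted into the anchor for unit 2, where the whole sequence would be run again.
- Comparison: the chosen plan uses auxiliaries but needs fewer redox and protecting-group operations per unit, and its formyl group links unit 1 to unit 2 without a separate functional-group exchange.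

**Alternative 3:** Ring D is cut at C2′–C3′ and O1′–C2′ in a [4+1] sense.

- Forward key step: KOH would convert sulfone A6 into ortho-quinone methide A8 and sulfonium salt A7 into its ylide. Carbon–carbon bond formation followed by displacement of the sulfide by the phenoxide would give bromide A5.
- Merits: ring D is formed from two separately made halves in one step, with the trans geometry that this annulation normally gives. In convergence it is better than the aldol, reduction and cyclisation sequence used here.
- Weak points: nothing in A7 or A8 controls the absolute configuration of the new pair relative to unit 1, whose stereocentres are remote. A chiral sulfide would be needed, or a one-to-one mixture of diastereomers accepted. A8 bears a β-silyloxy substituent, and its precursor A6 can eliminate silanolate on deprotonation. Unit 1 must still be made in enantiopure form by other means.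
- Comparison: the chosen plan takes three steps for ring D where this road takes one. It sets against that reagent control at C3′ in aldol adduct 22 and a ring closure to 25 whose trans outcome is thermodynamically backed.

Key step: step 11

Assumptions and conventions:
- Alcohol 9 and both antipodes of 4-benzyloxazolidin-2-one are taken as purchased.
- BrZnCH2CO2Et is used as a preformed THF solution (from ethyl bromoacetate and zinc).
- Mixed anhydride 6 is not purified; its filtered THF solution is divided and used at once in steps 6 and 13.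
- Unprimed locants refer to unit 1, primed locants to unit 2.
- In names, ArP = 2-(benzyloxy)-5-(1,3-dioxolan-2-yl)-3-methoxyphenyl.
- In names, U1 = (2R,3S)-7-methoxy-2-[3-methoxy-4-(triisopropylsilyloxy)phenyl]-3-[(triisopropylsilyloxy)methyl]-2,3-dihydrobenzofuran-5-yl.

## Route

Step 1
Reactants: 1 5-bromovanillin
Product: 2 4-(benzyloxy)-3-bromo-5-methoxybenzaldehyde
Conditions: BnBr, K2CO3, DMF, 60 °C
Reagents that add atoms: benzyl bromide, BrCc1ccccc1
Why: Williamson etherification of an acidic phenol; the benzyl ether survives enolate, hydride and acetal chemistry and is removed later by hydrogenolysis.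

Step 2
Reactants: 2 4-(benzyloxy)-3-bromo-5-methoxybenzaldehyde
Product: 3 2-[4-(benzyloxy)-3-bromo-5-methoxyphenyl]-1,3-dioxolane
Conditions: HOCH2CH2OH, TsOH·H2O (cat.), toluene, reflux, Dean–Stark
Reagents that add atoms: ethylene glycol, OCCO
Why: Acid-catalysed acetalisation with azeotropic removal of water masks the aldehyde against the zinc enolate, the sodium enolate and the borohydride used later.

Step 3
Reactants: 3 2-[4-(benzyloxy)-3-bromo-5-methoxyphenyl]-1,3-dioxolane
Product: 4 ethyl 2-[2-(benzyloxy)-5-(1,3-dioxolan-2-yl)-3-methoxyphenyl]acetate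
Conditions: BrZnCH2CO2Et (THF solution), Pd2(dba)3 (cat.), XPhos (cat.), THF, 60 °C
Reagents that add atoms: (2-ethoxy-2-oxoethyl)zinc bromide, CCOC(=O)C[Zn]Br
Why: Negishi-type coupling of an aryl bromide with a Reformatsky reagent under zerovalent palladium and a bulky biarylphosphine; the nearly neutral zinc enolate leaves the acetal alone and cannot undergo Claisen condensation, and the ethyl ester can later be cleaved by base without acid.

Step 4
Reactants: 4 ethyl 2-[2-(benzyloxy)-5-(1,3-dioxolan-2-yl)-3-methoxyphenyl]acetate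
Product: 5 2-[2-(benzyloxy)-5-(1,3-dioxolan-2-yl)-3-methoxyphenyl]acetic acid
Conditions: LiOH·H2O, THF–MeOH–H2O, rt; then 1 M HCl to pH 4–5, 0 °C
Reagents that add atoms: lithium hydroxide, [Li+].[OH-]
Why: Saponification; the cold, only weakly acidic work-up should free the acid while the dioxolane of the electron-rich arene is kept.

Step 5
Reactants: 5 2-[2-(benzyloxy)-5-(1,3-dioxolan-2-yl)-3-methoxyphenyl]acetic acid
Product: 6 2-[2-(benzyloxy)-5-(1,3-dioxolan-2-yl)-3-methoxyphenyl]acetic pivalic anhydride
Conditions: t-BuCOCl (1.0 equiv), Et3N, THF, −20 °C; Et3N·HCl filtered off under N2; filtrate used at once in two portions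
Reagents that add atoms: pivaloyl chloride, CC(C)(C)C(Cl)=O
Why: Mixed-anhydride formation from the triethylammonium carboxylate and a hindered acid chloride; neither acid nor strong base touches the acetal, and a single batch of the acylating agent serves both auxiliary acylations.

Step 6
Reactants: 6 2-[2-(benzyloxy)-5-(1,3-dioxolan-2-yl)-3-methoxyphenyl]acetic pivalic anhydride; 7 (S)-4-benzyloxazolidin-2-one
Product: 8 (S)-4-benzyl-3-[2-(ArP)acetyl]oxazolidin-2-one
Conditions: LiCl, Et3N, THF, −20 °C to rt
Reagents that add atoms: none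
Why: N-acylation of the oxazolidinone by a mixed pivalic anhydride (LiCl/Et3N variant); attack occurs at the less hindered arylacetyl carbonyl, and pivalate is the leaving group.

Step 7
Reactants: 9 4-(benzyloxy)-3-methoxybenzyl alcohol
Product: 10 4-(benzyloxy)-3-methoxybenzyl bromide
Conditions: PBr3, Et2O, 0 °C
Reagents that add atoms: phosphorus tribromide, BrP(Br)Br
Why: Standard conversion of an electron-rich benzylic alcohol into its bromide; the bromide is used at once because it is prone to self-alkylation on storage.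

Step 8
Reactants: 8 (S)-4-benzyl-3-[2-(ArP)acetyl]oxazolidin-2-one; 10 4-(benzyloxy)-3-methoxybenzyl bromide
Product: 12 (S)-4-benzyl-3-{(S)-2-(ArP)-3-[4-(benzyloxy)-3-methoxyphenyl]propanoyl}oxazolidin-2-one, via sodium (Z)-enolate 11 (not isolated)
Conditions: NaN(SiMe3)2, THF, −78 °C; then 10, −78 to −40 °C
Reagents that add atoms: none
Why: Evans alkylation: the chelated (Z)-enolate is benzylated on the face away from the benzyl group of the auxiliary, which sets the future C3 as (S); low temperature and a reactive benzylic bromide keep proton exchange at the acidic α-aryl centre slow.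

Step 9
Reactants: 12 (S)-4-benzyl-3-{(S)-2-(ArP)-3-[4-(benzyloxy)-3-methoxyphenyl]propanoyl}oxazolidin-2-one
Product: 13 (S)-2-(ArP)-3-[4-(benzyloxy)-3-methoxyphenyl]propan-1-ol
Conditions: LiBH4, MeOH (1.1 equiv), THF, 0 °C
Reagents that add atoms: none
Why: Reductive cleavage of the imide at its exocyclic carbonyl gives the primary alcohol and returns the auxiliary; once reduced, the stereocentre is no longer acidic.

Step 10
Reactants: 13 (S)-2-(ArP)-3-[4-(benzyloxy)-3-methoxyphenyl]propan-1-ol
Product: 15 4-hydroxy-3-[(S)-1-hydroxy-3-(4-hydroxy-3-methoxyphenyl)propan-2-yl]-5-methoxybenzaldehyde, via diphenol acetal 14 (not isolated)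
Conditions: H2 (1 atm), 10% Pd/C, EtOAc–MeOH, rt; filter; then 1 M aq HCl, THF, rt
Reagents that add atoms: water, O
Why: Hydrogenolysis of the two aryl benzyl ethers should be faster than cleavage of the cyclic acetal, and the aldehyde is released by acetal hydrolysis only after the catalyst is removed, so it is never exposed to hydrogen.

Step 11
Reactants: 15 4-hydroxy-3-[(S)-1-hydroxy-3-(4-hydroxy-3-methoxyphenyl)propan-2-yl]-5-methoxybenzaldehyde
Product: 17 (2R,3S)-2-(4-hydroxy-3-methoxyphenyl)-3-(hydroxymethyl)-7-methoxy-2,3-dihydrobenzofuran-5-carbaldehyde, via para-quinone methide 16 (not isolated)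
Conditions: DDQ (1.05 equiv), CH2Cl2–1,4-dioxane (5:1), 0 °C to rt
Reagents that add atoms: none
Why: DDQ should complex the electron-rich guaiacol ring A and remove hydride from the benzylic methylene para to its hydroxyl, and loss of the phenolic proton then gives para-quinone methide 16. The closest known reaction type is the dehydrogenation of 4-alkyl-2-methoxyphenols to para-quinone methides by DDQ or Ag2O and their capture by oxygen nucleophiles, including intramolecular capture by phenols as in oxidative flavan syntheses from 1,3-diarylpropanes. Ring C closes by a 5-exo-trig 1,6-conjugate addition of the ring-B phenol oxygen to the exocyclic methide carbon C2, which restores the aromaticity of ring A. The new centre C2 is controlled by C3: in the closing transition state the quinoid ring turns away from the hydroxymethyl group, giving the trans (2R,3S) ring. The acidic hydroquinone by-product can re-open any cis isomer through the same quinone methide and funnel it to the more stable trans form. The step needs oxidation of ring A only, and this is secured by the para-formyl group on ring B, which raises the oxidation potential of that phenol and leaves it no benzylic hydrogen para to its oxygen. The primary alcohol cannot compete as a nucleophile because it could only form a four-membered ring. A second dehydrogenation of 17 towards the benzofuran is held back by using one equivalent of oxidant at low temperature.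

Step 12
Reactants: 17 (2R,3S)-2-(4-hydroxy-3-methoxyphenyl)-3-(hydroxymethyl)-7-methoxy-2,3-dihydrobenzofuran-5-carbaldehyde
Product: 18 (2R,3S)-7-methoxy-2-[3-methoxy-4-(triisopropylsilyloxy)phenyl]-3-[(triisopropylsilyloxy)methyl]-2,3-dihydrobenzofuran-5-carbaldehyde
Conditions: i-Pr3SiCl (2.5 equiv), imidazole, DMF, rt
Reagents that add atoms: triisopropylsilyl chloride, CC(C)[Si](Cl)(C(C)C)C(C)C
Why: Silylation of the phenol and the primary alcohol in one operation; capping the ring-A phenol also shuts off re-opening of ring C through the quinone methide.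

Step 13
Reactants: 6 2-[2-(benzyloxy)-5-(1,3-dioxolan-2-yl)-3-methoxyphenyl]acetic pivalic anhydride; 19 (R)-4-benzyloxazolidin-2-one
Product: 20 (R)-4-benzyl-3-[2-(ArP)acetyl]oxazolidin-2-one
Conditions: LiCl, Et3N, THF, −20 °C to rt
Reagents that add atoms: none
Why: Same mixed-anhydride N-acylation as in step 6, run on the second portion of 6; the antipodal auxiliary is needed because the boron aldol uses the enolate face opposite to the one used in the chelated alkylation.

Step 14
Reactants: 20 (R)-4-benzyl-3-[2-(ArP)acetyl]oxazolidin-2-one; 18 (2R,3S)-7-methoxy-2-[3-methoxy-4-(triisopropylsilyloxy)phenyl]-3-[(triisopropylsilyloxy)methyl]-2,3-dihydrobenzofuran-5-carbaldehyde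
Product: 22 (R)-4-benzyl-3-[(2R,3R)-2-(ArP)-3-hydroxy-3-(U1)propanoyl]oxazolidin-2-one, via dibutylboron (Z)-enolate 21 (not isolated)
Conditions: Bu2BOTf, i-Pr2NEt, CH2Cl2, −78 to 0 °C; then 18, −78 to 0 °C; pH 7 buffer, MeOH, 30% H2O2, 0 °C
Reagents that add atoms: none
Why: Evans syn-aldol through a closed chair transition state of the (Z)-boron enolate with the auxiliary dipole turned away; the auxiliary fixes the α-carbon (the future C3′) and the remote stereocentres of 18 have no say. The carbinol configuration is incidental because that centre is ionised in step 16.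

Step 15
Reactants: 22 (R)-4-benzyl-3-[(2R,3R)-2-(ArP)-3-hydroxy-3-(U1)propanoyl]oxazolidin-2-one
Product: 23 (1R,2S)-2-(ArP)-1-(U1)propane-1,3-diol
Conditions: LiBH4, MeOH (1.1 equiv), THF, 0 °C
Reagents that add atoms: none
Why: Reductive removal of the auxiliary from an aldol adduct; fast hydride delivery at 0 °C should outrun retro-aldol cleavage, and the acetal and silyl ethers are inert.

Step 16
Reactants: 23 (1R,2S)-2-(ArP)-1-(U1)propane-1,3-diol
Product: 25 (2R,3S)-3-(hydroxymethyl)-7-methoxy-2-(U1)-2,3-dihydrobenzofuran-5-carbaldehyde, via phenol triol acetal 24 (not isolated)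
Conditions: H2 (1 atm), 10% Pd/C, EtOAc, rt; filter; then 1 M aq HCl, THF, rt
Reagents that add atoms: water, O
Why: Hydrogenolysis frees the ring-E phenol; dilute acid then ionises the benzylic C–OH bond (stabilised by O1 in the para position), and the phenol captures the cation in a 5-exo closure trans to the C3′ substituent, with reversible ionisation as thermodynamic back-up. The same acid hydrolyses the acetal, and the primary hydroxyl cannot compete because it would form an oxetane.

Step 17
Reactants: 25 (2R,3S)-3-(hydroxymethyl)-7-methoxy-2-(U1)-2,3-dihydrobenzofuran-5-carbaldehyde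
Product: 26 ethyl (E)-3-[(2R,3S)-3-(hydroxymethyl)-7-methoxy-2-(U1)-2,3-dihydrobenzofuran-5-yl]acrylate
Conditions: Ph3P=CHCO2Et, toluene, 60 °C
Reagents that add atoms: ethyl (triphenylphosphoranylidene)acetate, CCOC(=O)C=P(c1ccccc1)(c1ccccc1)c1ccccc1
Why: Wittig olefination with a stabilised ylide is (E)-selective with aryl aldehydes and, being neutral, tolerates the free primary alcohol and the benzylic ethers.

Step 18
Reactants: 26 ethyl (E)-3-[(2R,3S)-3-(hydroxymethyl)-7-methoxy-2-(U1)-2,3-dihydrobenzofuran-5-yl]acrylate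
Product: 27 (E)-3-[(2R,3S)-3-(hydroxymethyl)-7-methoxy-2-(U1)-2,3-dihydrobenzofuran-5-yl]prop-2-en-1-ol
Conditions: i-Bu2AlH (excess), CH2Cl2, −78 °C; aq potassium sodium tartrate
Reagents that add atoms: none
Why: 1,2-Reduction of a cinnamate to the allylic alcohol at low temperature, as is routine for ferulate-type esters; silyl ethers and benzylic aryl ethers are untouched.

Step 19
Reactants: 27 (E)-3-[(2R,3S)-3-(hydroxymethyl)-7-methoxy-2-(U1)-2,3-dihydrobenzofuran-5-yl]prop-2-en-1-ol
Product: 28 (E)-3-[(2R,3S)-2-{(2R,3S)-2-(4-hydroxy-3-methoxyphenyl)-3-(hydroxymethyl)-7-methoxy-2,3-dihydrobenzofuran-5-yl}-3-(hydroxymethyl)-7-methoxy-2,3-dihydrobenzofuran-5-yl]prop-2-en-1-ol (target)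
Conditions: Bu4NF, THF, 0 °C to rt
Reagents that add atoms: none
Why: Fluoride cleaves the aryl and the alkyl triisopropylsilyl ethers under mildly basic conditions that spare the acid-sensitive cinnamyl alcohol and both benzylic C–O bonds; no stereocentre is touched.

## Compound list

1 | 5-bromovanillin | COc1cc(C=O)cc(Br)c1O | starting material
2 | 4-(benzyloxy)-3-bromo-5-methoxybenzaldehyde | COc1cc(C=O)cc(Br)c1OCc1ccccc1 | intermediate
3 | 2-[4-(benzyloxy)-3-bromo-5-methoxyphenyl]-1,3-dioxolane | COc1cc(C2OCCO2)cc(Br)c1OCc1ccccc1 | intermediate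
4 | ethyl 2-[2-(benzyloxy)-5-(1,3-dioxolan-2-yl)-3-methoxyphenyl]acetate | CCOC(=O)Cc1cc(C2OCCO2)cc(OC)c1OCc1ccccc1 | intermediate
5 | 2-[2-(benzyloxy)-5-(1,3-dioxolan-2-yl)-3-methoxyphenyl]acetic acid | OC(=O)Cc1cc(C2OCCO2)cc(OC)c1OCc1ccccc1 | intermediate
6 | 2-[2-(benzyloxy)-5-(1,3-dioxolan-2-yl)-3-methoxyphenyl]acetic pivalic anhydride (mixed anhydride of 5 with pivalic acid) | CC(C)(C)C(=O)OC(=O)Cc1cc(C2OCCO2)cc(OC)c1OCc1ccccc1 | intermediate
7 | (S)-4-benzyloxazolidin-2-one | O=C1N[C@@H](Cc2ccccc2)CO1 | starting material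
8 | (S)-4-benzyl-3-{2-[2-(benzyloxy)-5-(1,3-dioxolan-2-yl)-3-methoxyphenyl]acetyl}oxazolidin-2-one | O=C(Cc1cc(C2OCCO2)cc(OC)c1OCc1ccccc1)N1[C@@H](Cc2ccccc2)COC1=O | intermediate
9 | 4-(benzyloxy)-3-methoxybenzyl alcohol | COc1cc(CO)ccc1OCc1ccccc1 | starting material
10 | 4-(benzyloxy)-3-methoxybenzyl bromide | COc1cc(CBr)ccc1OCc1ccccc1 | intermediate
11 | sodium (Z)-enolate of 8 | [Na+].[O-]/C(=C\c1cc(C2OCCO2)cc(OC)c1OCc1ccccc1)N1[C@@H](Cc2ccccc2)COC1=O | intermediate (not isolated)
12 | (S)-4-benzyl-3-{(S)-2-[2-(benzyloxy)-5-(1,3-dioxolan-2-yl)-3-methoxyphenyl]-3-[4-(benzyloxy)-3-methoxyphenyl]propanoyl}oxazolidin-2-one | O=C([C@@H](Cc1ccc(OCc2ccccc2)c(OC)c1)c1cc(C2OCCO2)cc(OC)c1OCc1ccccc1)N1[C@@H](Cc2ccccc2)COC1=O | intermediate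
13 | (S)-2-[2-(benzyloxy)-5-(1,3-dioxolan-2-yl)-3-methoxyphenyl]-3-[4-(benzyloxy)-3-methoxyphenyl]propan-1-ol | OC[C@@H](Cc1ccc(OCc2ccccc2)c(OC)c1)c1cc(C2OCCO2)cc(OC)c1OCc1ccccc1 | intermediate
14 | 4-(1,3-dioxolan-2-yl)-2-[(S)-1-hydroxy-3-(4-hydroxy-3-methoxyphenyl)propan-2-yl]-6-methoxyphenol | OC[C@@H](Cc1ccc(O)c(OC)c1)c1cc(C2OCCO2)cc(OC)c1O | intermediate (not isolated)
15 | 4-hydroxy-3-[(S)-1-hydroxy-3-(4-hydroxy-3-methoxyphenyl)propan-2-yl]-5-methoxybenzaldehyde | OC[C@@H](Cc1ccc(O)c(OC)c1)c1cc(C=O)cc(OC)c1O | intermediate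
16 | 4-hydroxy-3-[(S)-1-hydroxy-3-(3-methoxy-4-oxocyclohexa-2,5-dien-1-ylidene)propan-2-yl]-5-methoxybenzaldehyde (para-quinone methide) | OC[C@@H](C=C1C=CC(=O)C(OC)=C1)c1cc(C=O)cc(OC)c1O | intermediate (not isolated)
17 | (2R,3S)-2-(4-hydroxy-3-methoxyphenyl)-3-(hydroxymethyl)-7-methoxy-2,3-dihydrobenzofuran-5-carbaldehyde | COc1cc([C@@H]2Oc3c(OC)cc(C=O)cc3[C@H]2CO)ccc1O | intermediate
18 | (2R,3S)-7-methoxy-2-[3-methoxy-4-(triisopropylsilyloxy)phenyl]-3-[(triisopropylsilyloxy)methyl]-2,3-dihydrobenzofuran-5-carbaldehyde | COc1cc([C@@H]2Oc3c(OC)cc(C=O)cc3[C@H]2CO[Si](C(C)C)(C(C)C)C(C)C)ccc1O[Si](C(C)C)(C(C)C)C(C)C | intermediate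
19 | (R)-4-benzyloxazolidin-2-one | O=C1N[C@H](Cc2ccccc2)CO1 | starting material
20 | (R)-4-benzyl-3-{2-[2-(benzyloxy)-5-(1,3-dioxolan-2-yl)-3-methoxyphenyl]acetyl}oxazolidin-2-one | O=C(Cc1cc(C2OCCO2)cc(OC)c1OCc1ccccc1)N1[C@H](Cc2ccccc2)COC1=O | intermediate
21 | dibutylboron (Z)-enolate of 20 | CCCCB(CCCC)O/C(=C\c1cc(C2OCCO2)cc(OC)c1OCc1ccccc1)N1[C@H](Cc2ccccc2)COC1=O | intermediate (not isolated)
22 | (R)-4-benzyl-3-[(2R,3R)-2-(ArP)-3-hydroxy-3-(U1)propanoyl]oxazolidin-2-one (syn-aldol adduct) | COc1cc([C@@H]2Oc3c(OC)cc([C@H](O)[C@H](C(=O)N4[C@H](Cc5ccccc5)COC4=O)c4cc(C5OCCO5)cc(OC)c4OCc4ccccc4)cc3[C@H]2CO[Si](C(C)C)(C(C)C)C(C)C)ccc1O[Si](C(C)C)(C(C)C)C(C)C | intermediate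
23 | (1R,2S)-2-(ArP)-1-(U1)propane-1,3-diol | COc1cc([C@@H]2Oc3c(OC)cc([C@H](O)[C@H](CO)c4cc(C5OCCO5)cc(OC)c4OCc4ccccc4)cc3[C@H]2CO[Si](C(C)C)(C(C)C)C(C)C)ccc1O[Si](C(C)C)(C(C)C)C(C)C | intermediate
24 | (1R,2S)-2-[5-(1,3-dioxolan-2-yl)-2-hydroxy-3-methoxyphenyl]-1-(U1)propane-1,3-diol | COc1cc([C@@H]2Oc3c(OC)cc([C@H](O)[C@H](CO)c4cc(C5OCCO5)cc(OC)c4O)cc3[C@H]2CO[Si](C(C)C)(C(C)C)C(C)C)ccc1O[Si](C(C)C)(C(C)C)C(C)C | intermediate (not isolated)
25 | (2R,3S)-3-(hydroxymethyl)-7-methoxy-2-(U1)-2,3-dihydrobenzofuran-5-carbaldehyde | COc1cc([C@@H]2Oc3c(OC)cc([C@@H]4Oc5c(OC)cc(C=O)cc5[C@H]4CO)cc3[C@H]2CO[Si](C(C)C)(C(C)C)C(C)C)ccc1O[Si](C(C)C)(C(C)C)C(C)C | intermediate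
26 | ethyl (E)-3-[(2R,3S)-3-(hydroxymethyl)-7-methoxy-2-(U1)-2,3-dihydrobenzofuran-5-yl]acrylate | COc1cc([C@@H]2Oc3c(OC)cc([C@@H]4Oc5c(OC)cc(/C=C/C(=O)OCC)cc5[C@H]4CO)cc3[C@H]2CO[Si](C(C)C)(C(C)C)C(C)C)ccc1O[Si](C(C)C)(C(C)C)C(C)C | intermediate
27 | (E)-3-[(2R,3S)-3-(hydroxymethyl)-7-methoxy-2-(U1)-2,3-dihydrobenzofuran-5-yl]prop-2-en-1-ol | COc1cc([C@@H]2Oc3c(OC)cc([C@@H]4Oc5c(OC)cc(/C=C/CO)cc5[C@H]4CO)cc3[C@H]2CO[Si](C(C)C)(C(C)C)C(C)C)ccc1O[Si](C(C)C)(C(C)C)C(C)C | intermediate
28 | (E)-3-[(2R,3S)-2-{(2R,3S)-2-(4-hydroxy-3-methoxyphenyl)-3-(hydroxymethyl)-7-methoxy-2,3-dihydrobenzofuran-5-yl}-3-(hydroxymethyl)-7-methoxy-2,3-dihydrobenzofuran-5-yl]prop-2-en-1-ol | COc1cc([C@@H]2Oc3c(OC)cc([C@@H]4Oc5c(OC)cc(/C=C/CO)cc5[C@H]4CO)cc3[C@H]2CO)ccc1O | target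

## Step count and risk assessment

Total: 19 steps. Longest linear sequence: 17 steps (steps 1–6, 8–12 and 14–19, from 5-bromovanillin 1); steps 7 and 13 are side branches.

**Step 11 (key step).** The most likely failure is over-oxidation. Product 17 is as electron-rich as substrate 15, so a second dehydrogenation at C2 (leading towards the benzofuran) or oxidative coupling at the free ortho position of ring A may compete with clean quinone methide formation.

The fallback reaches the same quinone methide by dehydration instead of dehydrogenation. It sets out from 9 and from imide 20 and returns at 17.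
- Alcohol 9 is oxidised with MnO2 to 4-(benzyloxy)-3-methoxybenzaldehyde F1.
- F1 is combined with boron enolate 21 under the conditions of step 14 to give syn-aldol adduct F2. The antipodal auxiliary gives the same C3 configuration as the alkylation route.
- LiBH4 gives diol F3.
- Hydrogenolysis over Pd/C gives tetraol acetal F4.
- Dilute aqueous HCl ionises the para-hydroxybenzylic alcohol of F4, the ring-B phenol closes ring C trans, and the acetal is hydrolysed, which gives 17.

**Step 14.** The most likely failures are erosion of α-facial control or retro-aldol cleavage, because the arylacetyl enolate is stabilised and the aldehyde is electron-rich. Opening of the aryl dioxolane by the boron triflate is a second concern.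

The fallback forms C2′–C3′ by alkylation and closes ring D by benzylic C–H oxidation. It sets out from 18 and from imide 8 and returns at 25.
- Aldehyde 18 is reduced with NaBH4 to benzylic alcohol F5.
- CBr4/PPh3 (Appel reaction) gives benzylic bromide F6.
- Sodium enolate 11, whose (S)-auxiliary has the correct sense for alkylation, is alkylated with F6 to give imide F7.
- LiBH4 gives alcohol F8.
- Hydrogenolysis over Pd/C gives phenol acetal F9.
- Dilute aqueous HCl hydrolyses the acetal and gives phenol aldehyde F10.
- DDQ abstracts hydride from the methylene para to O1 and the ring-E phenol closes ring D, giving 25. The ring-E phenol is shielded by its para-formyl group.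

**Step 16.** The most likely failures are fragmentation of the benzylic cation with loss of formaldehyde (or simple elimination) to a stilbene instead of ring closure, and hydrogenolytic loss of the activated benzylic hydroxyl during debenzylation.

The fallback closes ring D at the acyl oxidation level, before a hydroxymethyl group exists. It sets out from 22 and returns at 26.
- Hydrogenolysis of 22 gives phenol imide F11.
- Aqueous HCl in THF closes ring D and frees the aldehyde, giving imide aldehyde F12. Its acyl substituent cannot depart as formaldehyde.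
- The Wittig reagent of step 17 gives imide cinnamate F13.
- NaBH4 in THF–H2O removes the auxiliary reductively in preference to the conjugated ethyl ester and gives 26.

**Step 3.** The most likely failure is decay of the zinc enolate (protonation or self-condensation) outpacing coupling at the hindered aryl bromide with its ortho-alkoxy group.

The fallback installs the two-carbon arm by allylation and oxidative cleavage. It sets out from 3 and returns at 5.
- Suzuki–Miyaura coupling of 3 with allylboronic acid pinacol ester (Pd(PPh3)4, CsF, THF, reflux) gives allylarene F14.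
- Lemieux–Johnson cleavage (OsO4 cat., NaIO4, 2,6-lutidine) gives arylacetaldehyde F15.
- Pinnick oxidation (NaClO2, NaH2PO4, 2-methyl-2-butene) gives acid 5.

## Further compounds

F1 | step 11 | 4-(benzyloxy)-3-methoxybenzaldehyde | COc1cc(C=O)ccc1OCc1ccccc1
F2 | step 11 | (R)-4-benzyl-3-{(2R,3R)-2-[2-(benzyloxy)-5-(1,3-dioxolan-2-yl)-3-methoxyphenyl]-3-[4-(benzyloxy)-3-methoxyphenyl]-3-hydroxypropanoyl}oxazolidin-2-one | O=C(N1[C@H](Cc2ccccc2)COC1=O)[C@H](c1cc(C2OCCO2)cc(OC)c1OCc1ccccc1)[C@@H](O)c1ccc(OCc2ccccc2)c(OC)c1
F3 | step 11 | (1R,2S)-2-[2-(benzyloxy)-5-(1,3-dioxolan-2-yl)-3-methoxyphenyl]-1-[4-(benzyloxy)-3-methoxyphenyl]propane-1,3-diol | OC[C@H](c1cc(C2OCCO2)cc(OC)c1OCc1ccccc1)[C@@H](O)c1ccc(OCc2ccccc2)c(OC)c1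
F4 | step 11 | (1R,2S)-2-[5-(1,3-dioxolan-2-yl)-2-hydroxy-3-methoxyphenyl]-1-(4-hydroxy-3-methoxyphenyl)propane-1,3-diol | OC[C@H](c1cc(C2OCCO2)cc(OC)c1O)[C@@H](O)c1ccc(O)c(OC)c1
F5 | step 14 | [(2R,3S)-7-methoxy-2-[3-methoxy-4-(triisopropylsilyloxy)phenyl]-3-[(triisopropylsilyloxy)methyl]-2,3-dihydrobenzofuran-5-yl]methanol | COc1cc([C@@H]2Oc3c(OC)cc(CO)cc3[C@H]2CO[Si](C(C)C)(C(C)C)C(C)C)ccc1O[Si](C(C)C)(C(C)C)C(C)C
F6 | step 14 | (2R,3S)-5-(bromomethyl)-7-methoxy-2-[3-methoxy-4-(triisopropylsilyloxy)phenyl]-3-[(triisopropylsilyloxy)methyl]-2,3-dihydrobenzofuran | COc1cc([C@@H]2Oc3c(OC)cc(CBr)cc3[C@H]2CO[Si](C(C)C)(C(C)C)C(C)C)ccc1O[Si](C(C)C)(C(C)C)C(C)C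
F7 | step 14 | (S)-4-benzyl-3-[(S)-2-(ArP)-3-(U1)propanoyl]oxazolidin-2-one | COc1cc([C@@H]2Oc3c(OC)cc(C[C@H](C(=O)N4[C@@H](Cc5ccccc5)COC4=O)c4cc(C5OCCO5)cc(OC)c4OCc4ccccc4)cc3[C@H]2CO[Si](C(C)C)(C(C)C)C(C)C)ccc1O[Si](C(C)C)(C(C)C)C(C)C
F8 | step 14 | (S)-2-(ArP)-3-(U1)propan-1-ol | COc1cc([C@@H]2Oc3c(OC)cc(C[C@H](CO)c4cc(C5OCCO5)cc(OC)c4OCc4ccccc4)cc3[C@H]2CO[Si](C(C)C)(C(C)C)C(C)C)ccc1O[Si](C(C)C)(C(C)C)C(C)C
F9 | step 14 | 4-(1,3-dioxolan-2-yl)-2-[(S)-1-hydroxy-3-(U1)propan-2-yl]-6-methoxyphenol | COc1cc([C@@H]2Oc3c(OC)cc(C[C@H](CO)c4cc(C5OCCO5)cc(OC)c4O)cc3[C@H]2CO[Si](C(C)C)(C(C)C)C(C)C)ccc1O[Si](C(C)C)(C(C)C)C(C)C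
F10 | step 14 | 4-hydroxy-3-[(S)-1-hydroxy-3-(U1)propan-2-yl]-5-methoxybenzaldehyde | COc1cc([C@@H]2Oc3c(OC)cc(C[C@H](CO)c4cc(C=O)cc(OC)c4O)cc3[C@H]2CO[Si](C(C)C)(C(C)C)C(C)C)ccc1O[Si](C(C)C)(C(C)C)C(C)C
F11 | step 16 | (R)-4-benzyl-3-{(2R,3R)-2-[5-(1,3-dioxolan-2-yl)-2-hydroxy-3-methoxyphenyl]-3-hydroxy-3-(U1)propanoyl}oxazolidin-2-one | COc1cc([C@@H]2Oc3c(OC)cc([C@H](O)[C@H](C(=O)N4[C@H](Cc5ccccc5)COC4=O)c4cc(C5OCCO5)cc(OC)c4O)cc3[C@H]2CO[Si](C(C)C)(C(C)C)C(C)C)ccc1O[Si](C(C)C)(C(C)C)C(C)C
F12 | step 16 | (R)-4-benzyl-3-{[(2R,3R)-5-formyl-7-methoxy-2-(U1)-2,3-dihydrobenzofuran-3-yl]carbonyl}oxazolidin-2-one (2,3-trans) | COc1cc([C@@H]2Oc3c(OC)cc([C@@H]4Oc5c(OC)cc(C=O)cc5[C@H]4C(=O)N4[C@H](Cc5ccccc5)COC4=O)cc3[C@H]2CO[Si](C(C)C)(C(C)C)C(C)C)ccc1O[Si](C(C)C)(C(C)C)C(C)C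
F13 | step 16 | ethyl (E)-3-[(2R,3R)-3-{[(R)-4-benzyl-2-oxooxazolidin-3-yl]carbonyl}-7-methoxy-2-(U1)-2,3-dihydrobenzofuran-5-yl]acrylate (2,3-trans) | COc1cc([C@@H]2Oc3c(OC)cc([C@@H]4Oc5c(OC)cc(/C=C/C(=O)OCC)cc5[C@H]4C(=O)N4[C@H](Cc5ccccc5)COC4=O)cc3[C@H]2CO[Si](C(C)C)(C(C)C)C(C)C)ccc1O[Si](C(C)C)(C(C)C)C(C)C
F14 | step 3 | 2-[3-allyl-4-(benzyloxy)-5-methoxyphenyl]-1,3-dioxolane | C=CCc1cc(C2OCCO2)cc(OC)c1OCc1ccccc1
F15 | step 3 | 2-[2-(benzyloxy)-5-(1,3-dioxolan-2-yl)-3-methoxyphenyl]acetaldehyde | O=CCc1cc(C2OCCO2)cc(OC)c1OCc1ccccc1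
A1 | alternative 1 | trans,trans bis-dihydrobenzofuran triester (ring A triisopropylsilyl ether) | COc1cc([C@@H]2Oc3c(OC)cc([C@@H]4Oc5c(OC)cc(/C=C/C(=O)OC)cc5[C@H]4C(=O)OC)cc3[C@H]2C(=O)OC)ccc1O[Si](C(C)C)(C(C)C)C(C)C
A2 | alternative 1 | bis(aryldiazoacetate) with two benzylic aryl ether links | COc1cc(COc2c(OC)cc(COc3c(OC)cc(/C=C/C(=O)OC)cc3C(=[N+]=[N-])C(=O)OC)cc2C(=[N+]=[N-])C(=O)OC)ccc1O[Si](C(C)C)(C(C)C)C(C)C
A3 | alternative 2 | 2,3-syn 1-oxa-2-silacyclopentane | COc1cc([C@@H]2O[Si](C)(C)C[C@@H]2c3cc(Br)cc(OC)c3OCOC)ccc1OCOC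
A4 | alternative 2 | hydrodimethylsilyl ether of the 1,2-diaryl allylic alcohol | COc1cc([C@H](O[SiH](C)C)C(=C)c2cc(Br)cc(OC)c2OCOC)ccc1OCOC
A5 | alternative 3 | silyl-protected bis-dihydrobenzofuran aryl bromide | COc1cc([C@@H]2Oc3c(OC)cc([C@@H]4Oc5c(OC)cc(Br)cc5[C@H]4CO[Si](C(C)C)(C(C)C)C(C)C)cc3[C@H]2CO[Si](C(C)C)(C(C)C)C(C)C)ccc1O[Si](C(C)C)(C(C)C)C(C)C
A6 | alternative 3 | 4-bromo-2-methoxy-6-[1-tosyl-2-(triisopropylsilyloxy)ethyl]phenol | COc1cc(Br)cc(C(CO[Si](C(C)C)(C(C)C)C(C)C)S(=O)(=O)c2ccc(C)cc2)c1O
A7 | alternative 3 | unit-1 benzylic dimethylsulfonium bromide | COc1cc([C@@H]2Oc3c(OC)cc(C[S+](C)C)cc3[C@H]2CO[Si](C(C)C)(C(C)C)C(C)C)ccc1O[Si](C(C)C)(C(C)C)C(C)C.[Br-]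
A8 | alternative 3 | ring-E ortho-quinone methide | COC1=CC(Br)=CC(=CCO[Si](C(C)C)(C(C)C)C(C)C)C1=O
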